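**Retrosynthetic overview** (labdane numbering, C1–C20)
1. C12–C13 is cut last. Hydroboration of the 9-vinyl compound 17 and B-alkyl Suzuki–Miyaura coupling with bought 4-bromofuran-2(5H)-one 18 attaches the butenolide (ring D), which is never built.
2. C6–OAc and C5–H come from a C5=C6 silyl enol ether by proton and then hydride delivery, both from the α face, followed by acetylation. The C11=C12 vinyl group comes from a lactol (Wittig), and C1–H from C1–OH (Barton–McCombie).
3. Key disconnection: C7–C8 and C9–C10 are made together by intramolecular Diels–Alder reaction of the (S)-cyclohexenyl but-2-ynoate 8. The temporary C1–O–C11(=O) tether (ring C, a γ-lactone absent from the target) relays the C1 carbinol centre to quaternary C10. The tether is then dismantled, and its carbonyl carbon stays as C11.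
4. Enabling feature: ring B is a cyclohexene whose tetrasubstituted C8=C9 bond lies 1,4 to oxygen-bearing C6, next to an enolisable C5–H. At the enol ether level ring B is therefore a cyclohexa-1,4-diene, the retron of an alkyne Diels–Alder reaction. In addition, C11 on C9 is reached from C10 through only C1 and one oxygen.
5. Ring order: ring A is bought (β-cyclocitral), rings B and C form in step 7, ring C is opened and erased in steps 8–11, and ring D is attached in step 15.

Key step: step 7

Remark: the SMILES is read as 5α-H, 6β-OAc, 10β-CH3 (5S,6R,10S), that is 6β-acetoxylabda-8,13-dien-15,16-olide. The α/β descriptors refer to the usual labdane drawing.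

Step 1
Reactants: 1 β-cyclocitral
Product: 2 (±)-1-(2,6,6-trimethylcyclohex-1-en-1-yl)ethan-1-ol
Conditions: MeMgBr, Et2O, 0 °C → rt; aq NH4Cl
Reagents that add atoms: methylmagnesium bromide C[Mg]Br
Why: Grignard 1,2-addition to a hindered, non-enolisable enal should give the carbinol, whose racemic centre is erased in step 2.

Step 2
Reactants: 2 (±)-1-(2,6,6-trimethylcyclohex-1-en-1-yl)ethan-1-ol
Product: 3 1-(2,6,6-trimethylcyclohex-1-en-1-yl)ethan-1-one
Conditions: Pr4N[RuO4] (5 mol %), NMO, 4 Å MS, CH2Cl2, rt
Reagents that add atoms: none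
Why: Ley–Griffith oxidation works under neutral conditions, so the acid-labile allylic alcohol should be oxidised without dehydration.

Step 3
Reactants: 3 1-(2,6,6-trimethylcyclohex-1-en-1-yl)ethan-1-one
Product: 4 3-acetyl-2,4,4-trimethylcyclohex-2-en-1-one
Conditions: Rh2(cap)4 (dirhodium tetrakis(caprolactamate), 1 mol %), t-BuOOH (70 % aq), ClCH2CH2Cl, 40 °C
Reagents that add atoms: tert-butyl hydroperoxide CC(C)(C)OO
Why: Radical allylic C–H oxidation of an enone to an ene-dione should take the only allylic ring methylene (future C1), because its secondary C–H bonds are abstracted faster than those of the vinylic methyl group.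

Step 4
Reactants: 4 3-acetyl-2,4,4-trimethylcyclohex-2-en-1-one
Product: 5 (S)-1-(3-hydroxy-2,6,6-trimethylcyclohex-1-en-1-yl)ethan-1-one
Conditions: (R)-2-methyl-CBS-oxazaborolidine (20 mol %), catecholborane, toluene, −78 °C; MeOH, aq NaHCO3
Reagents that add atoms: none
Why: In this Corey–Bakshi–Shibata reduction the (R)-catalyst treats the methyl-bearing alkenyl flank of the ring carbonyl as the large group and should deliver hydride to give the (S)-carbinol (future 1α-O), while the acetyl carbonyl, held perpendicular to the alkene between three methyl groups, should be too shielded to compete.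

Step 5
Reactants: 5 (S)-1-(3-hydroxy-2,6,6-trimethylcyclohex-1-en-1-yl)ethan-1-one, 6 but-2-ynoic acid
Product: 7 (S)-3-acetyl-2,4,4-trimethylcyclohex-2-en-1-yl but-2-ynoate
Conditions: DCC, DMAP (cat.), CH2Cl2, 0 °C → rt
Reagents that add atoms: none
Why: Steglich esterification acylates the oxygen without touching the C–O bond, so the carbinol configuration is retained.

Step 6
Reactants: 7 (S)-3-acetyl-2,4,4-trimethylcyclohex-2-en-1-yl but-2-ynoate
Product: 8 (S)-3-[1-(tert-butyldimethylsilyloxy)vinyl]-2,4,4-trimethylcyclohex-2-en-1-yl but-2-ynoate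
Conditions: TBSOTf, Et3N, CH2Cl2, 0 °C
Reagents that add atoms: tert-butyldimethylsilyl triflate CC(C)(C)[Si](C)(C)OS(=O)(=O)C(F)(F)F
Why: Soft enolisation (silyl enol ether formation) should give only the cross-conjugated 2-silyloxydiene, because the acetyl group is twisted out of conjugation and acidifies only its own methyl protons, and the ynoate ester enolises far more slowly.

Step 7
Reactants: 8 (S)-3-[1-(tert-butyldimethylsilyloxy)vinyl]-2,4,4-trimethylcyclohex-2-en-1-yl but-2-ynoate
Product: 9 6-(tert-butyldimethylsilyloxy)-12,13,14,15,16-pentanorlabda-5,8-dien-11,1α-olide (tricyclic lactone, 1α-O, 10β-CH3)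
Conditions: toluene (0.02 M), BHT (cat.), sealed tube, 120 °C
Reagents that add atoms: none
Why: This is a thermal, concerted but asynchronous normal-electron-demand [4π+2π] cycloaddition in which the C7=C6(OTBS)–C5=C10 diene of 8 adds across the C8≡C9 triple bond of its own but-2-ynoate, making C7–C8 and C9–C10 together and leaving the C5=C6 silyl enol ether and the tetrasubstituted C8=C9 alkene. The closest known reaction type is the type 1 intramolecular Diels–Alder reaction of 3-vinylcyclohex-2-enyl alkynoates, which gives the same lactone-bridged hexahydronaphthalene core. Ring B closes as the six-membered cycloadduct ring with both components reacting suprafacially, and the five-membered lactone ring C (C1–O–C11–C9–C10) closes in the fused mode because the three-atom tether C1–O–C11 joins the diene terminus C10 to C9. The only new stereocentre, quaternary C10, is controlled by the C1 carbinol centre, since the short tether can bring the alkyne only to the diene face that carries the C1–O bond, which places C9 cis to the 1α-oxygen and leaves the methyl group β. The step needs regioselectivity (C9 to C10, C8 to C7), secured both by the tether and by the matched polarity of nucleophilic C7 in the 2-silyloxydiene with electrophilic C8 of the ynoate (para relation of C6–O and C11=O), and it needs the cycloaddition to outrun a 1,5-hydrogen shift of the diene, for which intramolecularity, the raised diene HOMO and the moderate temperature are relied upon. No endo/exo question arises because the dienophile is an alkyne.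

Step 8
Reactants: 9 tricyclic lactone
Product: 10 6-(tert-butyldimethylsilyloxy)-1α,11-epoxy-12,13,14,15,16-pentanorlabda-5,8-dien-11-ol (lactol, C11 epimers)
Conditions: i-Bu2AlH (1.1 equiv), CH2Cl2, −78 °C; Rochelle salt
Reagents that add atoms: none
Why: Partial lactone reduction should stop at the lactol because the aluminium hemiacetal is stable at −78 °C, and the new C11 centre is inconsequential since it becomes sp2 in step 9.

Step 9
Reactants: 10 lactol
Product: 12 6-(tert-butyldimethylsilyloxy)-13,14,15,16-tetranorlabda-5,8,11-trien-1α-ol, via hydroxy enal 11 (not isolated)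
Conditions: Ph3PCH3Br, KHMDS, THF, 0 °C → rt
Reagents that add atoms: methyltriphenylphosphonium bromide C[P+](c1ccccc1)(c1ccccc1)c1ccccc1.[Br-]
Why: Wittig methylenation of a lactol proceeds through its ring-opened conjugated hydroxy enal, a hindered enal of the β-cyclocitral type that is known to accept this ylide, and it frees the 1α-hydroxyl group.

Step 10
Reactants: 12 1α-hydroxy triene
Product: 13 O-phenyl thionocarbonate of 12
Conditions: PhOC(S)Cl, pyridine, DMAP (cat.), CH2Cl2, rt
Reagents that add atoms: O-phenyl chlorothionoformate ClC(=S)Oc1ccccc1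
Why: DMAP-catalysed thioacylation of the only free hydroxyl group installs the radical leaving group for the Barton–McCombie sequence and leaves the silyl enol ether and the diene untouched.

Step 11
Reactants: 13 O-phenyl thionocarbonate
Product: 14 6-(tert-butyldimethylsilyloxy)-13,14,15,16-tetranorlabda-5,8,11-triene
Conditions: Bu3SnH (0.3 M), AIBN (cat.), toluene, 85 °C
Reagents that add atoms: none
Why: Barton–McCombie deoxygenation erases the temporary C1 stereocentre, and the high stannane concentration should keep hydrogen transfer ahead of any 1,2-vinyl shift of the homoallylic C1 radical.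

Step 12
Reactants: 14 silyl enol ether triene
Product: 15 13,14,15,16-tetranorlabda-8,11-dien-6-one (5α-H, trans-fused)
Conditions: Bu4NF, AcOH, THF, −20 → 0 °C
Reagents that add atoms: none
Why: Buffered fluoride desilylation with kinetic C-protonation of the enolate should place the proton on the α face of C5, anti to the adjacent 10β-methyl group, which gives the trans ring fusion that is also thermodynamically preferred, and the buffer avoids enolisation towards C7.

Step 13
Reactants: 15 6-ketone
Product: 16 13,14,15,16-tetranorlabda-8,11-dien-6β-ol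
Conditions: LiAlH4, Et2O, −78 → 0 °C
Reagents that add atoms: none
Why: Substrate-controlled hydride reduction should occur from the α face, because the β face of C6 is closed by the syn-axial 10β- and 4β-methyl groups, and this gives the axial 6β-alcohol.

Step 14
Reactants: 16 6β-alcohol
Product: 17 13,14,15,16-tetranorlabda-8,11-dien-6β-yl acetate
Conditions: Ac2O, DMAP (cat.), pyridine, 50 °C
Reagents that add atoms: acetic anhydride CC(=O)OC(C)=O
Why: DMAP-catalysed acetylation with gentle heating should overcome the hindrance of the axial alcohol and retains the C6 configuration.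

Step 15
Reactants: 17 6β-acetoxy diene, 18 4-bromofuran-2(5H)-one
Product: 20 6β-acetoxylabda-8,13-dien-15,16-olide (target), via B-alkyl-9-BBN borane 19 (not isolated)
Conditions: 9-BBN, THF, 0 °C → rt; then 18, Pd(dppf)Cl2 (5 mol %), AsPh3, Cs2CO3, DMF–H2O, rt → 45 °C
Reagents that add atoms: none
Why: 9-BBN should add anti-Markovnikov to the terminal vinyl group only, since the tetrasubstituted C8=C9 bond is inert and the vinyl group is twisted out of conjugation, and B-alkyl Suzuki–Miyaura coupling with the β-bromobutenolide then forms C12–C13 under conditions that the hindered acetate tolerates.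

**Compound list**
1 | β-cyclocitral (2,6,6-trimethylcyclohex-1-ene-1-carbaldehyde) | CC1=C(C=O)C(C)(C)CCC1 | starting material
2 | (±)-1-(2,6,6-trimethylcyclohex-1-en-1-yl)ethan-1-ol | CC(O)C1=C(C)CCCC1(C)C | intermediate
3 | 1-(2,6,6-trimethylcyclohex-1-en-1-yl)ethan-1-one | CC(=O)C1=C(C)CCCC1(C)C | intermediate
4 | 3-acetyl-2,4,4-trimethylcyclohex-2-en-1-one | CC(=O)C1=C(C)C(=O)CCC1(C)C | intermediate
5 | (S)-1-(3-hydroxy-2,6,6-trimethylcyclohex-1-en-1-yl)ethan-1-one | CC(=O)C1=C(C)[C@@H](O)CCC1(C)C | intermediate
6 | but-2-ynoic acid | CC#CC(=O)O | starting material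
7 | (S)-3-acetyl-2,4,4-trimethylcyclohex-2-en-1-yl but-2-ynoate | CC(=O)C1=C(C)[C@@H](OC(=O)C#CC)CCC1(C)C | intermediate
8 | (S)-3-[1-(tert-butyldimethylsilyloxy)vinyl]-2,4,4-trimethylcyclohex-2-en-1-yl but-2-ynoate | C=C(O[Si](C)(C)C(C)(C)C)C1=C(C)[C@@H](OC(=O)C#CC)CCC1(C)C | intermediate
9 | 6-(TBSO)-12,13,14,15,16-pentanorlabda-5,8-dien-11,1α-olide (10β-CH3) | CC(C)(C)[Si](C)(C)OC1=C2C(C)(C)CC[C@@H]3OC(=O)C(=C(C)C1)[C@]23C | intermediate
10 | corresponding lactol (C11 epimers) | CC(C)(C)[Si](C)(C)OC1=C2C(C)(C)CC[C@@H]3OC(O)C(=C(C)C1)[C@]23C | intermediate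
11 | 1α-hydroxy-6-(TBSO)-12,13,14,15,16-pentanorlabda-5,8-dien-11-al (hydroxy enal) | CC(C)(C)[Si](C)(C)OC1=C2C(C)(C)CC[C@H](O)[C@]2(C)C(C=O)=C(C)C1 | intermediate
12 | 6-(TBSO)-13,14,15,16-tetranorlabda-5,8,11-trien-1α-ol | CC(C)(C)[Si](C)(C)OC1=C2C(C)(C)CC[C@H](O)[C@]2(C)C(C=C)=C(C)C1 | intermediate
13 | O-phenyl thionocarbonate of 12 | CC(C)(C)[Si](C)(C)OC1=C2C(C)(C)CC[C@H](OC(=S)Oc3ccccc3)[C@]2(C)C(C=C)=C(C)C1 | intermediate
14 | 6-(TBSO)-13,14,15,16-tetranorlabda-5,8,11-triene (10β-CH3) | CC(C)(C)[Si](C)(C)OC1=C2C(C)(C)CCC[C@]2(C)C(C=C)=C(C)C1 | intermediate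
15 | 13,14,15,16-tetranorlabda-8,11-dien-6-one (5α-H) | O=C1CC(C)=C(C=C)[C@@]2(C)CCCC(C)(C)[C@H]12 | intermediate
16 | 13,14,15,16-tetranorlabda-8,11-dien-6β-ol | O[C@@H]1CC(C)=C(C=C)[C@@]2(C)CCCC(C)(C)[C@H]12 | intermediate
17 | 13,14,15,16-tetranorlabda-8,11-dien-6β-yl acetate | CC(=O)O[C@@H]1CC(C)=C(C=C)[C@@]2(C)CCCC(C)(C)[C@H]12 | intermediate
18 | 4-bromofuran-2(5H)-one | O=C1C=C(Br)CO1 | starting material
19 | 12-(9-borabicyclo[3.3.1]nonan-9-yl)-13,14,15,16-tetranorlabd-8-en-6β-yl acetate | CC(=O)O[C@@H]1CC(C)=C(CCB3C4CCCC3CCC4)[C@@]2(C)CCCC(C)(C)[C@H]12 | intermediate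
20 | 6β-acetoxylabda-8,13-dien-15,16-olide, (5S,6R,10S) | CC(=O)O[C@@H]1CC(C)=C(CCC2=CC(=O)OC2)[C@@]2(C)CCCC(C)(C)[C@H]12 | target

**Total step count:** 15. **Longest linear sequence:** 15 (from 1; compounds 6 and 18 are bought).

**Steps most likely to fail**

Step 7.
- Risk: the cycloaddition may be too slow. The planar s-cis diene presses the silyloxy group against the C4 gem-dimethyl group, and the ester must adopt its less stable conformation. A thermal 1,5-hydrogen shift of the diene or loss of the silyl group could then take over.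
- Fallback: it sets out from 8 and comes back at 9, and it replaces the methyl-bearing dienophile by a doubly activated one.
- Reductive removal of the butynoate (i-Bu2AlH, CH2Cl2, −78 °C) gives the hydroxy silyl dienol ether F1.
- DCC coupling with 3-(p-tolylsulfonyl)propiolic acid gives the sulfonyl ynoate F2, which should cycloadd at or below room temperature to the 8-sulfonyl lactone F3.
- Me2CuLi (Et2O, −78 °C) then exchanges the sulfonyl group for methyl by conjugate addition–elimination and delivers 9.

Step 12.
- Risk: after desilylation the C7 methylene lies between the carbonyl group and the dienyl unit. It may lose a proton, so that the ring B alkene drifts into conjugation, and this would also blur the facial selectivity of protonation at C5.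
- Fallback: it sets out from 14 and comes back at 20. The silyl enol ether is carried through the coupling, so the ketone is unveiled only when the vinyl group is gone.
- 9-BBN gives the silyl enol ether borane F4, and coupling with 18 under the conditions of step 15 gives the silyl enol ether butenolide F5.
- Buffered fluoride gives the 6-oxo butenolide F6.
- Luche reduction (NaBH4, CeCl3·7H2O, MeOH, −20 °C), which spares the butenolide, gives the 6β-hydroxy butenolide F7, and acetylation as in step 14 gives 20.

Step 4.
- Risk: hydride may be delivered to the acetyl carbonyl, or enantioface discrimination at the ring carbonyl may be weak.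
- Fallback: it sets out from 4 and comes back at 5, and it replaces asymmetric reduction by enzymatic resolution.
- Luche reduction gives the racemic hydroxy ketone F8.
- Lipase-catalysed acylation (Candida antarctica lipase B, vinyl acetate, MTBE) should convert the faster-reacting (R)-enantiomer into the (R)-acetate F9. This leaves the (S)-alcohol 5, which is separated by chromatography.

**Further compounds**
F1 | step 7 | (S)-3-[1-(tert-butyldimethylsilyloxy)vinyl]-2,4,4-trimethylcyclohex-2-en-1-ol | C=C(O[Si](C)(C)C(C)(C)C)C1=C(C)[C@@H](O)CCC1(C)C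
F2 | step 7 | (S)-3-[1-(tert-butyldimethylsilyloxy)vinyl]-2,4,4-trimethylcyclohex-2-en-1-yl 3-(p-tolylsulfonyl)propiolate | C=C(O[Si](C)(C)C(C)(C)C)C1=C(C)[C@@H](OC(=O)C#CS(=O)(=O)c2ccc(C)cc2)CCC1(C)C
F3 | step 7 | 8-(p-tolylsulfonyl) analogue of lactone 9 (sulfonyl in place of the C8 methyl group) | CC(C)(C)[Si](C)(C)OC1=C2C(C)(C)CC[C@@H]3OC(=O)C(=C(C1)S(=O)(=O)c4ccc(C)cc4)[C@]23C
F4 | step 12 | 12-(9-borabicyclo[3.3.1]nonan-9-yl)-6-(TBSO)-13,14,15,16-tetranorlabda-5,8-diene | CC(C)(C)[Si](C)(C)OC1=C2C(C)(C)CCC[C@]2(C)C(CCB3C4CCCC3CCC4)=C(C)C1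
F5 | step 12 | 6-(TBSO)labda-5,8,13-trien-15,16-olide | CC(C)(C)[Si](C)(C)OC1=C2C(C)(C)CCC[C@]2(C)C(CCC3=CC(=O)OC3)=C(C)C1
F6 | step 12 | 6-oxolabda-8,13-dien-15,16-olide (5α-H) | O=C1CC(C)=C(CCC2=CC(=O)OC2)[C@@]2(C)CCCC(C)(C)[C@H]12
F7 | step 12 | 6β-hydroxylabda-8,13-dien-15,16-olide | O[C@@H]1CC(C)=C(CCC2=CC(=O)OC2)[C@@]2(C)CCCC(C)(C)[C@H]12
F8 | step 4 | (±)-1-(3-hydroxy-2,6,6-trimethylcyclohex-1-en-1-yl)ethan-1-one | CC(=O)C1=C(C)C(O)CCC1(C)C
F9 | step 4 | (R)-3-acetyl-2,4,4-trimethylcyclohex-2-en-1-yl acetate | CC(=O)C1=C(C)[C@H](OC(C)=O)CCC1(C)C
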